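## Structural features

The target is an 8-O-4' neolignan with two arenes and no other ring. Ring A (4-hydroxy-3,5-dimethoxyphenyl) carries the chain C7–C8–C9, and C8 is linked through an ether oxygen to C4' of ring B, a 2,6-dimethoxyphenyl unit that bears a 2,3-dihydroxypropyl chain C7'–C8'–C9' para to that oxygen. C7 (benzylic secondary carbinol, S) and C8 (aryloxy carbon, S) are neighbours and stand threo to each other. C8' (S) is separated from them by ring B and has to be set on its own. Fragile points are the electron-rich benzylic carbinol at C7, which ionises in acid once the para phenol is free, and any C7 carbonyl intermediate, in which H8 is acidic and O9 is a β-leaving group. The real difficulty is twofold: the hindered C8–O–C4' ether flanked by two methoxy groups must be made with defined configuration, and the threo relationship C7/C8 must be set. The plan uses that same array: the C8 ether oxygen and an ortho methoxy oxygen of ring B can hold magnesium together with a C7 aldehyde oxygen, which steers a ring A aryl nucleophile to one face of C7.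

## Logic of the disconnections

Target back to 13 (through 15 and 14): only protecting-group bonds are cut, namely the benzyl C–O bond on the ring A phenol, the two ketal C–O bonds on O8'/O9' and the O9–Si bond. These three groups are mutually orthogonal, so the forward order can be chosen freely. The order fluoride, then aqueous acetic acid, then hydrogenolysis keeps the para phenol masked during the only acidic step and ends with a filtration.

13 to 11 plus 12: the C1–C7 bond is cut. It is the only C–C bond between ring A and the chain and lies next to the existing stereocentre C8. Ring A becomes a symmetrical aryl nucleophile without stereochemical information, and 12 goes back to 2 by magnesium insertion. The forward step must give high 1,2-induction towards (7S) and must add faster than it enolises 11.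

11 to 10: no skeletal bond is cut; the C7 aldehyde is traced to a methyl ester. The ester is the configurationally stable storage form of the labile aldehyde. The forward reduction must stop at the aldehyde oxidation level and release it cold.

10 to 7 plus 9: the C8–O(aryl) bond is cut. This places the origin of C8 in the chiral pool, since SN2 inversion at the (R)-carbinol carbon of 9 gives (S). It separates the ring B phenol from a three-carbon glycerate and replaces a longer malonate and enzymatic desymmetrisation sequence, which is kept as the fallback. The forward step needs clean inversion with a phenol that has two ortho substituents.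

9 to 8: the O9–Si bond is cut. The bulky silyl group is chosen so that O9 does not coordinate magnesium later. The forward step needs selectivity for the primary hydroxyl.

7 to 5 (through 6), then 5 to 2 plus 3 (through 4), then 2 to 1: first the ketal C–O bonds and two benzyl C–O bonds are cut, then the aryl–CH2 bond C1'–C7', then the phenol benzyl ether. C8' arrives preformed in 3 and is not touched when the epoxide is opened at its CH2 terminus. The forward opening must be regioselective for the terminal carbon and must leave the oxirane stereocentre alone. One intermediate, 2, supplies both aromatic rings: as the aryllithium 4 for ring B and as the Grignard reagent 12 for ring A.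

## Other disconnections considered

Alternative 1: The cut is the aryl–CH2 bond C1'–C7', made last and not first. The ring B bromide A2, (4S,5S)-4-[4-(benzyloxy)-3,5-dimethoxyphenyl]-5-(4-bromo-2,6-dimethoxyphenoxy)-2,2-dimethyl-1,3-dioxane, would undergo bromine–lithium exchange and transmetalation with MgBr2. With CuBr·SMe2 as catalyst it would then open 3 at the CH2 terminus to give A1, the C9' benzyl ether with a free C8' hydroxyl and the 7,9-acetonide.
- In favour: ring B enters as plain 1, and the chiral epoxide is spent at the end. Either C8' epimer would come from one batch of A2, which is better than the chosen plan for analogue work. The dioxane would let the threo relationship be read from coupling constants. The end game would be two operations (acid, hydrogenolysis) against three, also better.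
- Against: A2 still contains C7 and C8, so the central stereochemical problem is only postponed and would need the same kind of solution with a bromine that must survive it. The advanced intermediate becomes the organometallic partner, which epoxide openings normally want in excess. Protonation of the metalated arene would waste late material.
- Comparison: the bond-forming event is an SN2 opening of 3 at its CH2 terminus by a ring B aryl metal, as in step 2 of the chosen plan, with copper catalysis of a Grignard reagent in place of BF3 activation towards an aryllithium. The two are equal on mechanism type and reliability. The chosen plan runs the opening on simple material. Step count would be about the same.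

Alternative 2: No skeletal bond is cut at the key step; the C7–H bond is formed and C7 and C8 are fixed together. The keto ester A4, ethyl 3-[4-(benzyloxy)-3,5-dimethoxyphenyl]-2-(4-{[(4S)-2,2-dimethyl-1,3-dioxolan-4-yl]methyl}-2,6-dimethoxyphenoxy)-3-oxopropanoate as a C8 epimer mixture, would come from O-alkylation of 7 with the bromo keto ester A5, ethyl 3-[4-(benzyloxy)-3,5-dimethoxyphenyl]-2-bromo-3-oxopropanoate. RuCl(p-cymene)[(R,R)-TsDPEN], a divalent ruthenium catalyst, with HCO2H/Et3N would reduce the ketone while C8 equilibrates through the enol. This would give A3, ethyl (2R,3S)-3-[4-(benzyloxy)-3,5-dimethoxyphenyl]-2-(4-{[(4S)-2,2-dimethyl-1,3-dioxolan-4-yl]methyl}-2,6-dimethoxyphenoxy)-3-hydroxypropanoate. Hydride reduction of its ester would meet the chosen route at 14.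
- In favour: both centres would be set by the catalyst from racemic material. There is no configurationally labile aldehyde and no cryogenic organometallic step. The aryl ether is formed by SN2 on an activated α-halo carbonyl compound, which is a better C–O bond construction for a hindered phenol than the Mitsunobu reaction of the chosen plan.
- Against: the syn (threo) versus anti (erythro) preference of such reductions depends on the α-substituent and would have to be established for a bulky aryloxy group. The ketone is deactivated by the para oxygen donor. The β-hydroxy ester A3 is open to retro-aldol cleavage during ester reduction.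
- Comparison: the alternative has catalyst control and the chosen plan has substrate control. The chosen plan has the clearer stereochemical model for threo, whereas the alternative has the more robust intermediates. Step count would be equal or one step longer.

Alternative 3: The cut is the C7–C8 bond. The allyl ether A7, (4S)-4-[3,5-dimethoxy-4-(prop-2-en-1-yloxy)benzyl]-2,2-dimethyl-1,3-dioxolane, would be metalated with sec-BuLi, and boron would be introduced with (Ipc)2BOMe and BF3·OEt2. Addition to the aldehyde A8, 4-(benzyloxy)-3,5-dimethoxybenzaldehyde, through a closed chair transition state would give A6, (1S,2S)-1-[4-(benzyloxy)-3,5-dimethoxyphenyl]-2-(4-{[(4S)-2,2-dimethyl-1,3-dioxolan-4-yl]methyl}-2,6-dimethoxyphenoxy)but-3-en-1-ol. Oxidative cleavage of the vinyl group and reduction would again reach 14.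
- In favour: one step would form the C7–C8 bond and both stereocentres. The Z geometry translates into threo and the terpene ligands set the absolute sense. No epimerisable aldehyde is involved. On stereochemical economy this is better than the chosen plan, and it would be about one step shorter.
- Against: deprotonation of an aryl allyl ether is less well behaved than that of alkyl allyl ethers, because Wittig-type rearrangement and ring or benzylic metalation compete. The Z-selective metalation relies on oxygen–lithium chelation, which is weak for an aryl ether. The alkene cleavage must spare two electron-rich arenes. One carbon and a stoichiometric chiral reagent are discarded.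
- Comparison: the alternative gives reagent control over two centres, and the chosen plan gives chelate control over one centre with the other bought from the chiral pool. The chosen plan is judged more predictable at the metalation stage and the alternative more elegant.

Key step: step 8

Assumption: 8 (methyl (R)-glycerate) is treated as a purchasable chiral-pool ester. Locants C7–C9 and C7'–C9' denote the chains on ring A and ring B.

## Route

Step 1

Reactants: 1 4-bromo-2,6-dimethoxyphenol

Product: 2 2-(benzyloxy)-5-bromo-1,3-dimethoxybenzene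

Conditions: BnBr, K2CO3, DMF, rt to 50 °C

Reagents that add atoms: benzyl bromide, BrCc1ccccc1

Why: Williamson etherification of an acidic phenol with a reactive benzylic halide; the aryl bromide is inert to carbonate. The product serves both as the ring B building block and as the source of the ring A nucleophile.

Step 2

Reactants: 2 2-(benzyloxy)-5-bromo-1,3-dimethoxybenzene; 3 (S)-benzyl glycidyl ether, (2S)-2-[(benzyloxy)methyl]oxirane

Product: 5 (2S)-1-(benzyloxy)-3-[4-(benzyloxy)-3,5-dimethoxyphenyl]propan-2-ol, via aryllithium 4 (not isolated)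

Conditions: 2 (1.5 equiv), n-BuLi (1.45 equiv), THF, −78 °C; 3 (1.0 equiv), then BF3·OEt2 (1.5 equiv), −78 °C; aq. NH4Cl

Reagents that add atoms: none

Why: Bromine–lithium exchange gives the aryllithium, and BF3·OEt2 activates the oxirane oxygen so that the aryllithium opens the epoxide by SN2 at the unsubstituted CH2 carbon at −78 °C (Lewis-acid-promoted organolithium epoxide opening). The stereocentre of 3 is not touched and becomes C8' (S); the slight deficit of n-BuLi keeps free butyllithium from competing for the epoxide.

Step 3

Reactants: 5 (2S)-1-(benzyloxy)-3-[4-(benzyloxy)-3,5-dimethoxyphenyl]propan-2-ol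

Product: 6 (2S)-3-(4-hydroxy-3,5-dimethoxyphenyl)propane-1,2-diol

Conditions: H2 (1 atm), 10% Pd/C, MeOH, rt

Reagents that add atoms: none

Why: Catalytic hydrogenolysis cleaves the aryl and the primary alkyl benzyl ether in one operation; the homobenzylic secondary alcohol has no benzylic C–O bond and is not affected.

Step 4

Reactants: 6 (2S)-3-(4-hydroxy-3,5-dimethoxyphenyl)propane-1,2-diol

Product: 7 4-{[(4S)-2,2-dimethyl-1,3-dioxolan-4-yl]methyl}-2,6-dimethoxyphenol

Conditions: Me2C(OMe)2, PPTS (cat.), acetone, rt

Reagents that add atoms: 2,2-dimethoxypropane, COC(C)(C)OC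

Why: Acid-catalysed transketalisation closes the five-membered isopropylidene ketal on the terminal 1,2-diol. A phenol forms no stable mixed ketal, so the hydroxyl needed for the aryl ether stays free.

Step 5

Reactants: 8 methyl (2R)-2,3-dihydroxypropanoate

Product: 9 methyl (2R)-2-hydroxy-3-[(triisopropylsilyl)oxy]propanoate

Conditions: TIPSCl, imidazole, CH2Cl2, 0 °C → rt

Reagents that add atoms: triisopropylsilyl chloride, CC(C)[Si](Cl)(C(C)C)C(C)C

Why: Silylation with a bulky chlorosilane is selective for the primary hydroxyl over the less nucleophilic secondary α-hydroxy ester hydroxyl; the stereocentre is not involved.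

Step 6

Reactants: 7 4-{[(4S)-2,2-dimethyl-1,3-dioxolan-4-yl]methyl}-2,6-dimethoxyphenol; 9 methyl (2R)-2-hydroxy-3-[(triisopropylsilyl)oxy]propanoate

Product: 10 methyl (2S)-2-(4-{[(4S)-2,2-dimethyl-1,3-dioxolan-4-yl]methyl}-2,6-dimethoxyphenoxy)-3-[(triisopropylsilyl)oxy]propanoate

Conditions: PPh3, DIAD, toluene, 0 °C → rt

Reagents that add atoms: none

Why: Mitsunobu etherification: the phenol (pKa about 10) protonates the betaine, and the phenoxide displaces the oxyphosphonium group at the ester α-carbon with inversion, converting the (R)-carbinol into the (S)-aryl ether that is C8. SN2 at a carbon α to an ester is accelerated, which should offset the two ortho methoxy groups.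

Step 7

Reactants: 10 methyl (2S)-2-(4-{[(4S)-2,2-dimethyl-1,3-dioxolan-4-yl]methyl}-2,6-dimethoxyphenoxy)-3-[(triisopropylsilyl)oxy]propanoate

Product: 11 (2S)-2-(4-{[(4S)-2,2-dimethyl-1,3-dioxolan-4-yl]methyl}-2,6-dimethoxyphenoxy)-3-[(triisopropylsilyl)oxy]propanal

Conditions: i-Bu2AlH (1.1 equiv), CH2Cl2, −78 °C; MeOH, then aq. potassium sodium tartrate (KNaC4H4O6)

Reagents that add atoms: none

Why: Partial reduction of an ester with i-Bu2AlH at low temperature; the aluminium hemiacetal is stabilised by the α-aryloxy oxygen and collapses only on work-up. The aldehyde is therefore released cold and neutral and is used at once without chromatography, which should keep C8 intact.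

Step 8

Reactants: 11 (2S)-2-(4-{[(4S)-2,2-dimethyl-1,3-dioxolan-4-yl]methyl}-2,6-dimethoxyphenoxy)-3-[(triisopropylsilyl)oxy]propanal; 2 2-(benzyloxy)-5-bromo-1,3-dimethoxybenzene

Product: 13 (1S,2S)-1-[4-(benzyloxy)-3,5-dimethoxyphenyl]-2-(4-{[(4S)-2,2-dimethyl-1,3-dioxolan-4-yl]methyl}-2,6-dimethoxyphenoxy)-3-[(triisopropylsilyl)oxy]propan-1-ol, via aryl Grignard reagent 12 (not isolated)

Conditions: 2, Mg turnings, THF (minimum volume), 45 °C, then diluted with CH2Cl2; added to 11 and MgBr2·OEt2 (3 equiv) in CH2Cl2, −78 °C; aq. NH4Cl

Reagents that add atoms: none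

Why: Magnesium inserts into the C–Br bond of 2 and gives 12, while MgBr2 binds the aldehyde oxygen and the C8 aryl ether oxygen of 11 in a five-membered chelate, with an ortho methoxy oxygen of ring B available as a third donor, which fixes the C7–C8 rotamer with O7 and O8 syn-periplanar. The aryl group of 12 then adds to the carbonyl carbon by polar 1,2-addition from the face that carries H8, away from the CH2OSi(i-Pr)3 branch. The closest known reaction type is the Cram-chelate addition of Grignard reagents to α-alkoxy aldehydes in the presence of MgBr2·OEt2 in CH2Cl2. No ring is closed; the chelate is only a transient metallacycle. The single new stereocentre, C7, is controlled by C8 through 1,2-asymmetric induction, and attack anti to C9 on the (8S)-chelate gives (7S), that is the threo carbinol. The step needs chelate addition to outrun the open Felkin–Anh or Cornforth pathway, which would give the erythro epimer, and it needs addition to outrun α-deprotonation, which would epimerise C8 or expel the silanolate. The first should be secured by the 2,6-dimethoxyphenoxy donor set, by the bulky silyl ether on O9 that does not coordinate and so shuts off a six-membered chelate, and by excess MgBr2 in a medium that is mostly CH2Cl2 and holds only the little THF brought in with 12; the second by the low basicity of an aryl Grignard reagent at −78 °C and by the unhindered nucleophilic carbon, which is meta to both methoxy groups.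

Step 9

Reactants: 13 (1S,2S)-1-[4-(benzyloxy)-3,5-dimethoxyphenyl]-2-(4-{[(4S)-2,2-dimethyl-1,3-dioxolan-4-yl]methyl}-2,6-dimethoxyphenoxy)-3-[(triisopropylsilyl)oxy]propan-1-ol

Product: 14 (1S,2S)-1-[4-(benzyloxy)-3,5-dimethoxyphenyl]-2-(4-{[(4S)-2,2-dimethyl-1,3-dioxolan-4-yl]methyl}-2,6-dimethoxyphenoxy)propane-1,3-diol

Conditions: Bu4NF, THF, 0 °C → rt

Reagents that add atoms: none

Why: Fluoride cleavage of the silyl ether, driven by the strong Si–F bond; the ketal, the benzyl ether and both stereocentres are inert to these conditions.

Step 10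

Reactants: 14 (1S,2S)-1-[4-(benzyloxy)-3,5-dimethoxyphenyl]-2-(4-{[(4S)-2,2-dimethyl-1,3-dioxolan-4-yl]methyl}-2,6-dimethoxyphenoxy)propane-1,3-diol

Product: 15 (1S,2S)-1-[4-(benzyloxy)-3,5-dimethoxyphenyl]-2-{4-[(2S)-2,3-dihydroxypropyl]-2,6-dimethoxyphenoxy}propane-1,3-diol

Conditions: AcOH/H2O (4:1), rt

Reagents that add atoms: none

Why: Mild aqueous-acid hydrolysis of a terminal isopropylidene ketal. The ring A oxygen is still benzylated and is twisted out of conjugation by its two methoxy neighbours, so the C7 carbinol should ionise only slowly and keep its configuration.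

Step 11

Reactants: 15 (1S,2S)-1-[4-(benzyloxy)-3,5-dimethoxyphenyl]-2-{4-[(2S)-2,3-dihydroxypropyl]-2,6-dimethoxyphenoxy}propane-1,3-diol

Product: 16 (1S,2S)-2-{4-[(2S)-2,3-dihydroxypropyl]-2,6-dimethoxyphenoxy}-1-(4-hydroxy-3,5-dimethoxyphenyl)propane-1,3-diol

Conditions: H2 (1 atm), 10% Pd/C, EtOAc/EtOH, rt

Reagents that add atoms: none

Why: Hydrogenolysis of a phenolic benzyl ether is fast at room temperature and atmospheric pressure and should be much faster than cleavage of the C7–OH or C8–OAr bond. Filtration and evaporation give the polar product without aqueous work-up.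

## Compound list

```
1 | 4-bromo-2,6-dimethoxyphenol | COc1cc(Br)cc(OC)c1O | starting material
2 | 2-(benzyloxy)-5-bromo-1,3-dimethoxybenzene | COc1cc(Br)cc(OC)c1OCc1ccccc1 | intermediate
3 | (S)-benzyl glycidyl ether, (2S)-2-[(benzyloxy)methyl]oxirane | C1[C@H](O1)COCc1ccccc1 | starting material
4 | [4-(benzyloxy)-3,5-dimethoxyphenyl]lithium | [Li]c1cc(OC)c(OCc2ccccc2)c(OC)c1 | intermediate (not isolated)
5 | (2S)-1-(benzyloxy)-3-[4-(benzyloxy)-3,5-dimethoxyphenyl]propan-2-ol | COc1cc(C[C@H](O)COCc2ccccc2)cc(OC)c1OCc1ccccc1 | intermediate
6 | (2S)-3-(4-hydroxy-3,5-dimethoxyphenyl)propane-1,2-diol | COc1cc(C[C@H](O)CO)cc(OC)c1O | intermediate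
7 | 4-{[(4S)-2,2-dimethyl-1,3-dioxolan-4-yl]methyl}-2,6-dimethoxyphenol | COc1cc(C[C@H]2COC(C)(C)O2)cc(OC)c1O | intermediate
8 | methyl (2R)-2,3-dihydroxypropanoate | COC(=O)[C@H](O)CO | starting material
9 | methyl (2R)-2-hydroxy-3-[(triisopropylsilyl)oxy]propanoate | COC(=O)[C@H](O)CO[Si](C(C)C)(C(C)C)C(C)C | intermediate
10 | methyl (2S)-2-(4-{[(4S)-2,2-dimethyl-1,3-dioxolan-4-yl]methyl}-2,6-dimethoxyphenoxy)-3-[(triisopropylsilyl)oxy]propanoate | COC(=O)[C@@H](Oc1c(OC)cc(C[C@H]2COC(C)(C)O2)cc1OC)CO[Si](C(C)C)(C(C)C)C(C)C | intermediate
11 | (2S)-2-(4-{[(4S)-2,2-dimethyl-1,3-dioxolan-4-yl]methyl}-2,6-dimethoxyphenoxy)-3-[(triisopropylsilyl)oxy]propanal | O=C[C@H](CO[Si](C(C)C)(C(C)C)C(C)C)Oc1c(OC)cc(C[C@H]2COC(C)(C)O2)cc1OC | intermediate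
12 | [4-(benzyloxy)-3,5-dimethoxyphenyl]magnesium bromide | COc1cc([Mg]Br)cc(OC)c1OCc1ccccc1 | intermediate (not isolated)
13 | (1S,2S)-1-[4-(benzyloxy)-3,5-dimethoxyphenyl]-2-(4-{[(4S)-2,2-dimethyl-1,3-dioxolan-4-yl]methyl}-2,6-dimethoxyphenoxy)-3-[(triisopropylsilyl)oxy]propan-1-ol | COc1cc([C@H](O)[C@H](CO[Si](C(C)C)(C(C)C)C(C)C)Oc2c(OC)cc(C[C@H]3COC(C)(C)O3)cc2OC)cc(OC)c1OCc1ccccc1 | intermediate
14 | (1S,2S)-1-[4-(benzyloxy)-3,5-dimethoxyphenyl]-2-(4-{[(4S)-2,2-dimethyl-1,3-dioxolan-4-yl]methyl}-2,6-dimethoxyphenoxy)propane-1,3-diol | COc1cc([C@H](O)[C@H](CO)Oc2c(OC)cc(C[C@H]3COC(C)(C)O3)cc2OC)cc(OC)c1OCc1ccccc1 | intermediate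
15 | (1S,2S)-1-[4-(benzyloxy)-3,5-dimethoxyphenyl]-2-{4-[(2S)-2,3-dihydroxypropyl]-2,6-dimethoxyphenoxy}propane-1,3-diol | COc1cc([C@H](O)[C@H](CO)Oc2c(OC)cc(C[C@H](O)CO)cc2OC)cc(OC)c1OCc1ccccc1 | intermediate
16 | (1S,2S)-2-{4-[(2S)-2,3-dihydroxypropyl]-2,6-dimethoxyphenoxy}-1-(4-hydroxy-3,5-dimethoxyphenyl)propane-1,3-diol | COc1cc([C@H](O)[C@H](CO)Oc2c(OC)cc(C[C@H](O)CO)cc2OC)cc(OC)c1O | target
```

## Step count and least certain steps

Total step count: 11. Longest linear sequence: 10 steps (steps 1–4 and 6–11, from 1 to 16). Step 5 is a one-step branch, and 2 is drawn on a second time in step 8.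

Step 8 (key step). The facial discrimination may be insufficient: an aryl ether oxygen is a weaker donor than an alkyl ether oxygen, and the THF brought in with the Grignard reagent or the dioxolane oxygens compete for magnesium, so the open-chain pathway may leak erythro product. The organometallic may also enolise 11, with loss of configuration at C8 or β-elimination of silanolate. The fallback sets out from 11 and 12 and moves the control of C7 from the addition to a later reduction. The addition is run without any demand on selectivity and gives 13 together with its C7 epimer, (1R,2S)-1-[4-(benzyloxy)-3,5-dimethoxyphenyl]-2-(4-{[(4S)-2,2-dimethyl-1,3-dioxolan-4-yl]methyl}-2,6-dimethoxyphenoxy)-3-[(triisopropylsilyl)oxy]propan-1-ol F1. Dess–Martin oxidation converges both on the aryl ketone (2S)-1-[4-(benzyloxy)-3,5-dimethoxyphenyl]-2-(4-{[(4S)-2,2-dimethyl-1,3-dioxolan-4-yl]methyl}-2,6-dimethoxyphenoxy)-3-[(triisopropylsilyl)oxy]propan-1-one F2. Reduction with LiBH(s-Bu)3 in THF at −78 °C uses a bulky, non-chelating hydride that should follow the Felkin–Anh model (hydride anti to the C8–OAr bond). This should give the threo carbinol, and the route is rejoined at 13.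

Step 7. The reduction may run on to the primary alcohol, and the configuration at C8 may erode while the aldehyde is liberated and handled. The fallback sets out from 10: exhaustive reduction with LiBH4 in THF gives the stable primary alcohol (2R)-2-(4-{[(4S)-2,2-dimethyl-1,3-dioxolan-4-yl]methyl}-2,6-dimethoxyphenoxy)-3-[(triisopropylsilyl)oxy]propan-1-ol F3, whose enantiopurity can be assayed at leisure. Oxidation with Dess–Martin periodinane buffered with NaHCO3, immediately before step 8, returns to the route at 11.

Step 6. The substitution may be sluggish, because the phenol has two ortho substituents and the carbinol carbon is branched. The activated alcohol would then be consumed by alkylation of the hydrazide or by elimination, and some stereochemical leakage is possible if the displacement is not cleanly SN2. The fallback sets out from 7 and sets C8 by enzymatic desymmetrisation and not by chiral-pool inversion. O-alkylation with diethyl bromomalonate (K2CO3, acetone) gives diethyl 2-(4-{[(4S)-2,2-dimethyl-1,3-dioxolan-4-yl]methyl}-2,6-dimethoxyphenoxy)propanedioate F4. LiAlH4 reduction gives the prochiral diol 2-(4-{[(4S)-2,2-dimethyl-1,3-dioxolan-4-yl]methyl}-2,6-dimethoxyphenoxy)propane-1,3-diol F5. Monoacetylation with Burkholderia cepacia lipase and vinyl acetate is intended to give (2S)-2-(4-{[(4S)-2,2-dimethyl-1,3-dioxolan-4-yl]methyl}-2,6-dimethoxyphenoxy)-3-hydroxypropyl acetate F6. Silylation (TIPSOTf, 2,6-lutidine) gives (2R)-2-(4-{[(4S)-2,2-dimethyl-1,3-dioxolan-4-yl]methyl}-2,6-dimethoxyphenoxy)-3-[(triisopropylsilyl)oxy]propyl acetate F7. Methanolysis (K2CO3, MeOH) gives the primary alcohol F3 described under step 7, and buffered Dess–Martin oxidation returns to the route at 11. Which hydroxymethyl arm the enzyme acylates would have to be established by correlation of F3 with material that even a low-yielding step 6 supplies through 10.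

Step 10. The isopropylidene group may transfer to the freshly freed 7,9-diol. That would force longer acid exposure and then invite ionisation at C7, with loss of the threo configuration. The fallback sets out from 13 and reverses the order of the two deprotections. The dioxolane is hydrolysed with aqueous acetic acid while O9 is still silylated, so no 1,3-diol is available to capture the ketal; this gives (1S,2S)-1-[4-(benzyloxy)-3,5-dimethoxyphenyl]-2-{4-[(2S)-2,3-dihydroxypropyl]-2,6-dimethoxyphenoxy}-3-[(triisopropylsilyl)oxy]propan-1-ol F8. Desilylation with Bu4NF then returns to the route at 15.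

## Further compounds

```
F1 | step 8 | (1R,2S)-1-[4-(benzyloxy)-3,5-dimethoxyphenyl]-2-(4-{[(4S)-2,2-dimethyl-1,3-dioxolan-4-yl]methyl}-2,6-dimethoxyphenoxy)-3-[(triisopropylsilyl)oxy]propan-1-ol | COc1cc([C@@H](O)[C@H](CO[Si](C(C)C)(C(C)C)C(C)C)Oc2c(OC)cc(C[C@H]3COC(C)(C)O3)cc2OC)cc(OC)c1OCc1ccccc1
F2 | step 8 | (2S)-1-[4-(benzyloxy)-3,5-dimethoxyphenyl]-2-(4-{[(4S)-2,2-dimethyl-1,3-dioxolan-4-yl]methyl}-2,6-dimethoxyphenoxy)-3-[(triisopropylsilyl)oxy]propan-1-one | COc1cc(C(=O)[C@H](CO[Si](C(C)C)(C(C)C)C(C)C)Oc2c(OC)cc(C[C@H]3COC(C)(C)O3)cc2OC)cc(OC)c1OCc1ccccc1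
F3 | step 7 | (2R)-2-(4-{[(4S)-2,2-dimethyl-1,3-dioxolan-4-yl]methyl}-2,6-dimethoxyphenoxy)-3-[(triisopropylsilyl)oxy]propan-1-ol | OC[C@H](CO[Si](C(C)C)(C(C)C)C(C)C)Oc1c(OC)cc(C[C@H]2COC(C)(C)O2)cc1OC
F4 | step 6 | diethyl 2-(4-{[(4S)-2,2-dimethyl-1,3-dioxolan-4-yl]methyl}-2,6-dimethoxyphenoxy)propanedioate | CCOC(=O)C(Oc1c(OC)cc(C[C@H]2COC(C)(C)O2)cc1OC)C(=O)OCC
F5 | step 6 | 2-(4-{[(4S)-2,2-dimethyl-1,3-dioxolan-4-yl]methyl}-2,6-dimethoxyphenoxy)propane-1,3-diol | OCC(CO)Oc1c(OC)cc(C[C@H]2COC(C)(C)O2)cc1OC
F6 | step 6 | (2S)-2-(4-{[(4S)-2,2-dimethyl-1,3-dioxolan-4-yl]methyl}-2,6-dimethoxyphenoxy)-3-hydroxypropyl acetate | CC(=O)OC[C@H](CO)Oc1c(OC)cc(C[C@H]2COC(C)(C)O2)cc1OC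
F7 | step 6 | (2R)-2-(4-{[(4S)-2,2-dimethyl-1,3-dioxolan-4-yl]methyl}-2,6-dimethoxyphenoxy)-3-[(triisopropylsilyl)oxy]propyl acetate | CC(=O)OC[C@H](CO[Si](C(C)C)(C(C)C)C(C)C)Oc1c(OC)cc(C[C@H]2COC(C)(C)O2)cc1OC
F8 | step 10 | (1S,2S)-1-[4-(benzyloxy)-3,5-dimethoxyphenyl]-2-{4-[(2S)-2,3-dihydroxypropyl]-2,6-dimethoxyphenoxy}-3-[(triisopropylsilyl)oxy]propan-1-ol | COc1cc([C@H](O)[C@H](CO[Si](C(C)C)(C(C)C)C(C)C)Oc2c(OC)cc(C[C@H](O)CO)cc2OC)cc(OC)c1OCc1ccccc1
A1 | alternative 1 | (2S)-1-(benzyloxy)-3-(4-{[(4S,5S)-4-[4-(benzyloxy)-3,5-dimethoxyphenyl]-2,2-dimethyl-1,3-dioxan-5-yl]oxy}-3,5-dimethoxyphenyl)propan-2-ol | COc1cc([C@@H]2OC(C)(C)OC[C@@H]2Oc2c(OC)cc(C[C@H](O)COCc3ccccc3)cc2OC)cc(OC)c1OCc1ccccc1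
A2 | alternative 1 | (4S,5S)-4-[4-(benzyloxy)-3,5-dimethoxyphenyl]-5-(4-bromo-2,6-dimethoxyphenoxy)-2,2-dimethyl-1,3-dioxane | COc1cc([C@@H]2OC(C)(C)OC[C@@H]2Oc2c(OC)cc(Br)cc2OC)cc(OC)c1OCc1ccccc1
A3 | alternative 2 | ethyl (2R,3S)-3-[4-(benzyloxy)-3,5-dimethoxyphenyl]-2-(4-{[(4S)-2,2-dimethyl-1,3-dioxolan-4-yl]methyl}-2,6-dimethoxyphenoxy)-3-hydroxypropanoate | COc1cc([C@H](O)[C@H](C(=O)OCC)Oc2c(OC)cc(C[C@H]3COC(C)(C)O3)cc2OC)cc(OC)c1OCc1ccccc1
A4 | alternative 2 | ethyl 3-[4-(benzyloxy)-3,5-dimethoxyphenyl]-2-(4-{[(4S)-2,2-dimethyl-1,3-dioxolan-4-yl]methyl}-2,6-dimethoxyphenoxy)-3-oxopropanoate (both C2 epimers) | CCOC(=O)C(Oc1c(OC)cc(C[C@H]2COC(C)(C)O2)cc1OC)C(=O)c1cc(OC)c(OCc2ccccc2)c(OC)c1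
A5 | alternative 2 | ethyl 3-[4-(benzyloxy)-3,5-dimethoxyphenyl]-2-bromo-3-oxopropanoate (racemic) | CCOC(=O)C(Br)C(=O)c1cc(OC)c(OCc2ccccc2)c(OC)c1
A6 | alternative 3 | (1S,2S)-1-[4-(benzyloxy)-3,5-dimethoxyphenyl]-2-(4-{[(4S)-2,2-dimethyl-1,3-dioxolan-4-yl]methyl}-2,6-dimethoxyphenoxy)but-3-en-1-ol | COc1cc([C@H](O)[C@H](C=C)Oc2c(OC)cc(C[C@H]3COC(C)(C)O3)cc2OC)cc(OC)c1OCc1ccccc1
A7 | alternative 3 | (4S)-4-[3,5-dimethoxy-4-(prop-2-en-1-yloxy)benzyl]-2,2-dimethyl-1,3-dioxolane | C=CCOc1c(OC)cc(C[C@H]2COC(C)(C)O2)cc1OC
A8 | alternative 3 | 4-(benzyloxy)-3,5-dimethoxybenzaldehyde | COc1cc(C=O)cc(OC)c1OCc1ccccc1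
```
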